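**Plan**

Rings are lettered A (2,4,6-trihydroxyphenyl end) to F (3,4,5-trihydroxyphenyl end). In rings A, B and C the carbon holding the ether oxygen that points towards ring F (A-C1, B-C4, C-C4) sits between two hydroxyl-bearing carbons (A-C2/C6, B-C3/C5, C-C3/C5). If those six carbons carry CHO, the carbon between them is an SNAr site, and a Baeyer–Villiger oxidation later turns each C–CHO into C–OH.
Cuts in retrosynthetic order: nine O–CH3 bonds (rings A, D, E, F); the six flanking aryl C–OH bonds of rings A–C (back to C–CHO); the aryl–oxygen bonds at A-C1, B-C4 and C-C4 (fluoride displacement); the bond O–D-C2 (Ullmann); the bond O–F-C1 (Chan–Lam).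
Forward: all six benzene rings are bought and none is built. The chain grows one ring at a time from the F end: E–F, then D, C, B and A.
Each new phenol nucleophile is released from a formyl group by Baeyer–Villiger oxidation (rings E and D) or from a benzyl ether (rings C and B).
Stereochemistry: the target has no stereocentre and its diaryl ethers rotate freely, so nothing has to be set.

Key step: step 16

Remark: no compound of the main route is chiral, so the SMILES carry no stereodescriptors.

**Step 1**
Reactants: 1 4-methoxyphenol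
Product: 2 2-hydroxy-5-methoxyisophthalaldehyde
Conditions: (CH2)6N4 (4 equiv), TFA, reflux; then 4 M aq HCl, rt
Reagents that add atoms: hexamethylenetetramine, C1N2CN3CN1CN(C2)C3; water, O
Why: Double Duff formylation, in which the iminium ions released from hexamethylenetetramine attack both positions ortho to the free phenol (the para position is blocked by OMe) and internal hydride transfer followed by acid hydrolysis leaves the two formyl groups.

**Step 2**
Reactants: 2 2-hydroxy-5-methoxyisophthalaldehyde
Product: 4 2-fluoro-5-methoxyisophthalaldehyde (ring A fluoride), via aryl fluorosulfonate 3 (not isolated)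
Conditions: SO2F2 (1 atm), anhydrous NMe4F (3 equiv), DMF, rt to 60 °C
Reagents that add atoms: tetramethylammonium fluoride, C[N+](C)(C)C.[F-]; sulfuryl fluoride, O=S(=O)(F)F (atoms kept only in 3)
Why: Deoxyfluorination of an electron-poor phenol through its aryl fluorosulfonate, in which the phenoxide is sulfonylated by SO2F2 and fluoride then displaces fluorosulfate at the ipso carbon (SNAr), a carbon strongly activated by the two ortho formyl groups.

**Step 3**
Reactants: 5 4-(benzyloxy)phenol
Product: 6 4-(benzyloxy)-2,6-bis(hydroxymethyl)phenol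
Conditions: 37% aq CH2O (excess), NaOH (1.1 equiv), H2O–MeOH, rt; then AcOH
Reagents that add atoms: formaldehyde, C=O
Why: Lederer–Manasse hydroxymethylation, in which the phenoxide adds to formaldehyde at its two free ortho positions while the base-stable benzyl ether is untouched, which is why the hot TFA of step 1 is avoided here.

**Step 4**
Reactants: 6 4-(benzyloxy)-2,6-bis(hydroxymethyl)phenol
Product: 7 5-(benzyloxy)-2-hydroxyisophthalaldehyde
Conditions: activated MnO2 (excess), CHCl3, reflux
Reagents that add atoms: none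
Why: Selective MnO2 oxidation of benzylic alcohols, the standard passage from 2,6-bis(hydroxymethyl)phenols to 2-hydroxyisophthalaldehydes, which stops at the aldehyde and leaves the benzyl ether alone.

**Step 5**
Reactants: 7 5-(benzyloxy)-2-hydroxyisophthalaldehyde
Product: 9 5-(benzyloxy)-2-fluoroisophthalaldehyde (fluoride for rings B and C), via aryl fluorosulfonate 8 (not isolated)
Conditions: SO2F2 (1 atm), anhydrous NMe4F (3 equiv), DMF, rt to 60 °C
Reagents that add atoms: tetramethylammonium fluoride, C[N+](C)(C)C.[F-]; sulfuryl fluoride, O=S(=O)(F)F (atoms kept only in 8)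
Why: The same fluorosulfonate-mediated deoxyfluorination (SNAr by fluoride) as in step 2, the benzyl ether being inert to SO2F2 and to fluoride.

**Step 6**
Reactants: 10 syringaldehyde (4-hydroxy-3,5-dimethoxybenzaldehyde); 11 3,4,5-trimethoxyphenylboronic acid
Product: 12 3,5-dimethoxy-4-(3,4,5-trimethoxyphenoxy)benzaldehyde (E–F aldehyde)
Conditions: Cu(OAc)2 (1 equiv, kept divalent by air), pyridine, Et3N, 4 Å MS, CH2Cl2, dry air, rt
Reagents that add atoms: none
Why: Chan–Lam coupling, in which the aryl group passes from boron to a copper phenoxide and C–O reductive elimination follows with O2 as terminal oxidant, a reaction that accepts 2,6-disubstituted and electron-poor phenols because the hindered partner enters as the oxygen ligand and not as the aryl electrophile.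

**Step 7**
Reactants: 12 E–F aldehyde
Product: 14 3,5-dimethoxy-4-(3,4,5-trimethoxyphenoxy)phenol (E–F phenol), via E–F aryl formate 13 (not isolated)
Conditions: mCPBA, CH2Cl2, 0 °C to rt; aq Na2S2O3/NaHCO3 wash; then K2CO3 (cat.), MeOH, rt
Reagents that add atoms: meta-chloroperbenzoic acid, O=C(OO)c1cccc(Cl)c1
Why: Baeyer–Villiger oxidation of an electron-rich benzaldehyde (para aryloxy donor) should give the aryl formate by aryl migration, and mild methanolysis frees the ring E phenol.

**Step 8**
Reactants: 15 3,4,5-trimethoxybenzaldehyde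
Product: 16 2-bromo-3,4,5-trimethoxybenzaldehyde
Conditions: NBS, CHCl3, reflux
Reagents that add atoms: N-bromosuccinimide, O=C1CCC(=O)N1Br
Why: Electrophilic aromatic bromination, in which the two equivalent free positions are each ortho to one methoxy group and para to another, so that only one monobromide can form.

**Step 9**
Reactants: 14 E–F phenol; 16 2-bromo-3,4,5-trimethoxybenzaldehyde
Product: 17 2-[3,5-dimethoxy-4-(3,4,5-trimethoxyphenoxy)phenoxy]-3,4,5-trimethoxybenzaldehyde (D–E–F aldehyde)
Conditions: CuI (10 mol %), picolinic acid (20 mol %), K3PO4 (2 equiv), DMSO, 90 °C, Ar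
Reagents that add atoms: none
Why: Ligand-assisted Ullmann diaryl ether synthesis, in which the unhindered electron-rich phenoxide of 14 couples with an aryl bromide whose ortho formyl group eases C–Br activation at copper, picolinic acid being a ligand suited to ortho-substituted partners.

**Step 10**
Reactants: 17 D–E–F aldehyde
Product: 19 2-[3,5-dimethoxy-4-(3,4,5-trimethoxyphenoxy)phenoxy]-3,4,5-trimethoxyphenol (D–E–F phenol), via D–E–F aryl formate 18 (not isolated)
Conditions: mCPBA, CH2Cl2, 0 °C to rt; aq Na2S2O3/NaHCO3 wash; then K2CO3 (cat.), MeOH, rt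
Reagents that add atoms: meta-chloroperbenzoic acid, O=C(OO)c1cccc(Cl)c1
Why: Baeyer–Villiger oxidation with aryl migration favoured by the ortho aryloxy and para methoxy donors, followed by methanolysis of the formate to the ring D phenol.

**Step 11**
Reactants: 19 D–E–F phenol; 9 5-(benzyloxy)-2-fluoroisophthalaldehyde
Product: 20 C–D–E–F dialdehyde benzyl ether (19 joined through its phenolic oxygen to C2 of 5-(benzyloxy)isophthalaldehyde)
Conditions: K2CO3 (1.5 equiv), DMF, 50 °C, Ar
Reagents that add atoms: none
Why: SNAr by addition–elimination, in which the phenoxide adds to the C–F carbon, the two ortho formyl groups take up the Meisenheimer-type charge and fluoride leaves, a mechanism far less sensitive to ortho crowding than metal-catalysed etherification.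

**Step 12**
Reactants: 20 C–D–E–F dialdehyde benzyl ether
Product: 21 C–D–E–F dialdehyde phenol (free OH at C-C1)
Conditions: BCl3 (1 M in CH2Cl2, 5 equiv), C6HMe5 (3 equiv), CH2Cl2, −78 °C; H2O quench
Reagents that add atoms: none
Why: Lewis-acid debenzylation with a cation scavenger, in which BCl3 ionises the aryl benzyl ether at low temperature and pentamethylbenzene traps the benzyl cation (Friedel–Crafts alkylation), conditions that spare aryl methyl ethers, diaryl ethers and formyl groups and avoid the aldehyde reduction that hydrogenolysis could cause.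

**Step 13**
Reactants: 21 C–D–E–F dialdehyde phenol; 9 5-(benzyloxy)-2-fluoroisophthalaldehyde
Product: 22 B–C–D–E–F tetra-aldehyde benzyl ether
Conditions: K2CO3 (1.5 equiv), DMF, 60 °C, Ar
Reagents that add atoms: none
Why: Second SNAr round, in which fluoride is a much better nucleofuge than the aryloxide at the flanked ether carbon already in place and ring C is further deactivated while it carries the para phenoxide, so ether exchange should not compete.

**Step 14**
Reactants: 22 B–C–D–E–F tetra-aldehyde benzyl ether
Product: 23 B–C–D–E–F tetra-aldehyde phenol (free OH at B-C1)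
Conditions: BCl3 (1 M in CH2Cl2, 8 equiv), C6HMe5 (3 equiv), CH2Cl2, −78 °C; H2O quench
Reagents that add atoms: none
Why: The same BCl3/pentamethylbenzene debenzylation as in step 12, with more BCl3 to saturate the two additional formyl oxygens.

**Step 15**
Reactants: 23 B–C–D–E–F tetra-aldehyde phenol; 4 2-fluoro-5-methoxyisophthalaldehyde
Product: 24 hexa-aldehyde of the full A–F skeleton (two CHO each on rings A, B and C, nine OMe)
Conditions: K2CO3 (1.5 equiv), DMF, 60 °C, Ar
Reagents that add atoms: none
Why: Third SNAr round of the same type, with the ring B phenoxide displacing fluoride from the doubly formyl-activated ring A fluoride used in slight excess.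

**Step 16**
Reactants: 24 hexa-aldehyde
Product: 26 hexaphenol nonamethyl ether (OH at A-C2, A-C6, B-C3, B-C5, C-C3, C-C5), via hexaformate 25 (not isolated)
Conditions: mCPBA (10 equiv, CH2Cl2 solution dried over MgSO4), CH2Cl2, 0 °C to rt; aq Na2S2O3/NaHCO3 wash; then Et3N (cat.), degassed MeOH–THF, rt, Ar
Reagents that add atoms: meta-chloroperbenzoic acid, O=C(OO)c1cccc(Cl)c1
Why: Each formyl carbon adds the peracid to give a Criegee-type peroxy hemiacetal, and departure of 3-chlorobenzoate is coupled to a 1,2-shift of the ring carbon from carbon to oxygen, so six new aryl C–O bonds (A-C2, A-C6, B-C3, B-C5, C-C3, C-C5) arise as the formate esters of 25, which methanol then converts into free phenols and methyl formate. The closest known reaction type is the Baeyer–Villiger (Dakin-type) oxidation of ortho- or para-oxygenated benzaldehydes, commonly used after fluoride displacement on a fluorobenzaldehyde to turn the spent activating group into a hydroxyl; here it runs six times on one substrate. No ring is closed and no stereocentre is created. The selectivity needed is aryl over hydride migration at every site; it rests on the aryloxy oxygen ortho to each formyl group, whose lone pair supports the electron-poor migrating carbon, and each completed oxidation replaces a withdrawing formyl by a formyloxy group and so eases the second migration in the same ring. The second requirement, oxidation of CHO in preference to attack on the methoxylated rings D–F, is tested beforehand on the same rings in steps 7 and 10, and the new oxygens stay masked as formates until the peracid has been destroyed.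

**Step 17**
Reactants: 26 hexaphenol nonamethyl ether
Product: 27 target CNP0175585.0
Conditions: BBr3 (1 M in CH2Cl2, 25 equiv), CH2Cl2, −78 °C to rt; ice-water quench; reversed-phase purification under Ar
Reagents that add atoms: none
Why: Exhaustive BBr3 cleavage of aryl methyl ethers (Lewis-acid complexation, then SN2 attack of bromide at methyl), which cannot break the five diaryl ether bonds because an aryl carbon does not accept SN2 attack.

**Compound list**

1 | 4-methoxyphenol | COc1ccc(O)cc1 | starting material
2 | 2-hydroxy-5-methoxyisophthalaldehyde | COc1cc(C=O)c(O)c(C=O)c1 | intermediate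
3 | 2,6-diformyl-4-methoxyphenyl fluorosulfonate | COc1cc(C=O)c(OS(=O)(=O)F)c(C=O)c1 | intermediate
4 | 2-fluoro-5-methoxyisophthalaldehyde | COc1cc(C=O)c(F)c(C=O)c1 | intermediate
5 | 4-(benzyloxy)phenol | Oc1ccc(OCc2ccccc2)cc1 | starting material
6 | 4-(benzyloxy)-2,6-bis(hydroxymethyl)phenol | OCc1cc(OCc2ccccc2)cc(CO)c1O | intermediate
7 | 5-(benzyloxy)-2-hydroxyisophthalaldehyde | O=Cc1cc(OCc2ccccc2)cc(C=O)c1O | intermediate
8 | 4-(benzyloxy)-2,6-diformylphenyl fluorosulfonate | O=Cc1cc(OCc2ccccc2)cc(C=O)c1OS(=O)(=O)F | intermediate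
9 | 5-(benzyloxy)-2-fluoroisophthalaldehyde | O=Cc1cc(OCc2ccccc2)cc(C=O)c1F | intermediate
10 | syringaldehyde | COc1cc(C=O)cc(OC)c1O | starting material
11 | 3,4,5-trimethoxyphenylboronic acid | COc1cc(B(O)O)cc(OC)c1OC | starting material
12 | 3,5-dimethoxy-4-(3,4,5-trimethoxyphenoxy)benzaldehyde | COc1cc(C=O)cc(OC)c1Oc1cc(OC)c(OC)c(OC)c1 | intermediate
13 | 3,5-dimethoxy-4-(3,4,5-trimethoxyphenoxy)phenyl formate | COc1cc(OC=O)cc(OC)c1Oc1cc(OC)c(OC)c(OC)c1 | intermediate
14 | 3,5-dimethoxy-4-(3,4,5-trimethoxyphenoxy)phenol | COc1cc(O)cc(OC)c1Oc1cc(OC)c(OC)c(OC)c1 | intermediate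
15 | 3,4,5-trimethoxybenzaldehyde | COc1cc(C=O)cc(OC)c1OC | starting material
16 | 2-bromo-3,4,5-trimethoxybenzaldehyde | COc1cc(C=O)c(Br)c(OC)c1OC | intermediate
17 | D–E–F aldehyde | O=Cc1cc(OC)c(OC)c(OC)c1Oc1cc(OC)c(Oc2cc(OC)c(OC)c(OC)c2)c(OC)c1 | intermediate
18 | D–E–F aryl formate | O=COc1cc(OC)c(OC)c(OC)c1Oc1cc(OC)c(Oc2cc(OC)c(OC)c(OC)c2)c(OC)c1 | intermediate
19 | D–E–F phenol | Oc1cc(OC)c(OC)c(OC)c1Oc1cc(OC)c(Oc2cc(OC)c(OC)c(OC)c2)c(OC)c1 | intermediate
20 | C–D–E–F dialdehyde benzyl ether | O=Cc1cc(OCc2ccccc2)cc(C=O)c1Oc1cc(OC)c(OC)c(OC)c1Oc1cc(OC)c(Oc2cc(OC)c(OC)c(OC)c2)c(OC)c1 | intermediate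
21 | C–D–E–F dialdehyde phenol | O=Cc1cc(O)cc(C=O)c1Oc1cc(OC)c(OC)c(OC)c1Oc1cc(OC)c(Oc2cc(OC)c(OC)c(OC)c2)c(OC)c1 | intermediate
22 | B–C–D–E–F tetra-aldehyde benzyl ether | O=Cc1cc(OCc2ccccc2)cc(C=O)c1Oc1cc(C=O)c(Oc2cc(OC)c(OC)c(OC)c2Oc2cc(OC)c(Oc3cc(OC)c(OC)c(OC)c3)c(OC)c2)c(C=O)c1 | intermediate
23 | B–C–D–E–F tetra-aldehyde phenol | O=Cc1cc(O)cc(C=O)c1Oc1cc(C=O)c(Oc2cc(OC)c(OC)c(OC)c2Oc2cc(OC)c(Oc3cc(OC)c(OC)c(OC)c3)c(OC)c2)c(C=O)c1 | intermediate
24 | A–F hexa-aldehyde | COc1cc(C=O)c(Oc2cc(C=O)c(Oc3cc(C=O)c(Oc4cc(OC)c(OC)c(OC)c4Oc4cc(OC)c(Oc5cc(OC)c(OC)c(OC)c5)c(OC)c4)c(C=O)c3)c(C=O)c2)c(C=O)c1 | intermediate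
25 | A–F hexaformate | COc1cc(OC=O)c(Oc2cc(OC=O)c(Oc3cc(OC=O)c(Oc4cc(OC)c(OC)c(OC)c4Oc4cc(OC)c(Oc5cc(OC)c(OC)c(OC)c5)c(OC)c4)c(OC=O)c3)c(OC=O)c2)c(OC=O)c1 | intermediate
26 | A–F hexaphenol nonamethyl ether | COc1cc(O)c(Oc2cc(O)c(Oc3cc(O)c(Oc4cc(OC)c(OC)c(OC)c4Oc4cc(OC)c(Oc5cc(OC)c(OC)c(OC)c5)c(OC)c4)c(O)c3)c(O)c2)c(O)c1 | intermediate
27 | CNP0175585.0 | Oc1cc(O)c(Oc2cc(O)c(Oc3cc(O)c(Oc4cc(O)c(O)c(O)c4Oc4cc(O)c(Oc5cc(O)c(O)c(O)c5)c(O)c4)c(O)c3)c(O)c2)c(O)c1 | target

**Step count**

Total step count: 17.
Longest linear sequence: 11 steps (6, 7, 9, 10, 11, 12, 13, 14, 15, 16, 17).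

**Steps most likely to fail**

1. Step 16. Hydride migration instead of aryl migration in one or more of the six Criegee adducts would give carboxylic acids. Any per-site leakage multiplies over six sites, and the oxidation may also stall at partly converted stages. The fallback removes the competing hydrogen; it sets out from 24 and comes back at 26.
 - Sixfold addition of MeMgBr (THF, −78 °C) should give the hexakis(1-hydroxyethyl) compound F1. It forms as a mixture of diastereomers that the next operation erases.
 - Dess–Martin periodinane should then give the hexaacetyl compound F2.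
 - mCPBA with catalytic TFA in CH2Cl2 should give the hexaacetate F3, because in an aryl methyl ketone methyl does not out-migrate an oxygenated aryl group.
 - K2CO3 in MeOH under argon then gives 26.

2. Step 9. Activation of a C–Br bond wedged between CHO and OMe may be slow, so protodebromination and base-induced loss of the aldehyde could overtake the coupling. The fallback replaces the copper coupling by addition–elimination on a quinone; it sets out from 14 and comes back at 19.
 - Commercial 2,6-dimethoxy-1,4-benzoquinone is monobrominated (Br2, CHCl3) to 3-bromo-2,6-dimethoxy-1,4-benzoquinone F4.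
 - The phenoxide of 14 (K2CO3, DMF, 0 °C) replaces bromide by conjugate addition–elimination to give the aryloxyquinone F5.
 - Na2S2O4 reduces F5 to the hydroquinone F6.
 - Pivaloyl chloride in pyridine acylates the hydroxyl next to the ring hydrogen rather than the one between two methoxy groups, giving the monopivalate F7.
 - MeI/K2CO3 methylates the remaining hydroxyl to give the methylated pivalate F8.
 - NaOMe in MeOH removes the pivalate to give 19.

3. Step 5. Three processes could go wrong. Fluoride may attack sulfur instead of the ring carbon and return the phenoxide. That phenoxide may capture the product fluoride. Dissolved naked fluoride may degrade the dialdehyde. The fallback replaces the ester of hexavalent sulfur, attacked by soluble fluoride in DMF, with a carbon-centred uronium leaving group. That group is displaced within an ion pair in an apolar solvent, so there is no S–O cleavage path. It sets out from 7 and comes back at 9.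
 - 2-Chloro-1,3-bis(2,6-diisopropylphenyl)imidazolium chloride and CsF in toluene at 110 °C convert 7 into the 2-aryloxyimidazolium bifluoride F9.
 - F9 collapses by concerted fluoride delivery to the ipso carbon and gives 9.

**Further compounds**

F1 | step 16 | A–F hexakis(1-hydroxyethyl) compound (mixture of diastereomers) | COc1cc(C(C)O)c(Oc2cc(C(C)O)c(Oc3cc(C(C)O)c(Oc4cc(OC)c(OC)c(OC)c4Oc4cc(OC)c(Oc5cc(OC)c(OC)c(OC)c5)c(OC)c4)c(C(C)O)c3)c(C(C)O)c2)c(C(C)O)c1
F2 | step 16 | A–F hexaacetyl compound | COc1cc(C(C)=O)c(Oc2cc(C(C)=O)c(Oc3cc(C(C)=O)c(Oc4cc(OC)c(OC)c(OC)c4Oc4cc(OC)c(Oc5cc(OC)c(OC)c(OC)c5)c(OC)c4)c(C(C)=O)c3)c(C(C)=O)c2)c(C(C)=O)c1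
F3 | step 16 | A–F hexaacetate | COc1cc(OC(C)=O)c(Oc2cc(OC(C)=O)c(Oc3cc(OC(C)=O)c(Oc4cc(OC)c(OC)c(OC)c4Oc4cc(OC)c(Oc5cc(OC)c(OC)c(OC)c5)c(OC)c4)c(OC(C)=O)c3)c(OC(C)=O)c2)c(OC(C)=O)c1
F4 | step 9 | 3-bromo-2,6-dimethoxy-1,4-benzoquinone | COC1=CC(=O)C(Br)=C(OC)C1=O
F5 | step 9 | 3-(E–F aryloxy)-2,6-dimethoxy-1,4-benzoquinone | COC1=CC(=O)C(Oc2cc(OC)c(Oc3cc(OC)c(OC)c(OC)c3)c(OC)c2)=C(OC)C1=O
F6 | step 9 | 3-(E–F aryloxy)-2,6-dimethoxyhydroquinone | COc1cc(O)c(Oc2cc(OC)c(Oc3cc(OC)c(OC)c(OC)c3)c(OC)c2)c(OC)c1O
F7 | step 9 | monopivalate of F6 at the less hindered hydroxyl | COc1cc(OC(=O)C(C)(C)C)c(Oc2cc(OC)c(Oc3cc(OC)c(OC)c(OC)c3)c(OC)c2)c(OC)c1O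
F8 | step 9 | pivalate of D–E–F phenol 19 | COc1cc(OC(=O)C(C)(C)C)c(Oc2cc(OC)c(Oc3cc(OC)c(OC)c(OC)c3)c(OC)c2)c(OC)c1OC
F9 | step 5 | 2-[4-(benzyloxy)-2,6-diformylphenoxy]-1,3-bis(2,6-diisopropylphenyl)imidazolium bifluoride | CC(C)c1cccc(C(C)C)c1-n1cc[n+](-c2c(C(C)C)cccc2C(C)C)c1Oc1c(C=O)cc(OCc2ccccc2)cc1C=O.F.[F-]
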